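**Plan**

- Retrosynthesis: the ketone goes back to a benzylic alcohol and both CH2OH groups to vinyl groups. The dihydrobenzofuran is then cut at O1–C7a and C2–C3, and the open unit at its Cα–carbinol bond. This leaves two molecules of O‑silyl vanillin (rings A and D) and a furofuran carrying an (E)‑cinnamyl boronate on each aryl ring (B and C).
- Enabling feature: C3 of the dihydrobenzofuran and the α‑carbon of the ketone are homochiral benzylic carbons on the two aryl rings of a pseudo‑C2‑symmetric furofuran, each next to a guaiacyl C–O carbon. One catalyst‑controlled anti double allylboration therefore makes both, and only ring C, which carries a nonaflate at C7a ortho to C3a, can close the five‑membered O‑ring.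
- Forward order: furofuran first (dithiane conjugate addition/aldol on a menthyloxybutenolide, reduction, acid‑mediated double cyclisation). A Claisen rearrangement on ring C then installs the allyl group and unveils the phenol that becomes the nonaflate. Two‑directional C–H acetoxylation and borylation follow, then the key step, then vinyl → CH2OH, benzylic oxidation and desilylation.
- Stereochemistry: the furofuran bridgeheads come from the menthyloxy acetal (anti addition, trans aldol) and the aryl‑bearing carbons from exo‑selective ring closure. C2/C3 and Cα come from (S)‑TRIP plus (E)‑boronate geometry, and the anti adduct closes to the cis ring.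

Key step: step 13

Remark: the SMILES is read as a (1R,2S,5R,6S)-2,6-diaryl-3,7-dioxabicyclo[3.3.0]octane (pinoresinol type, both aryl groups exo), a cis-(2S,3S)-2-aryl-3-(hydroxymethyl)-2,3-dihydrobenzofuran and an (S)-configured ketone α‑carbon.
Assumption: (S)-TRIP, (S)-3,3'-bis(2,4,6-triisopropylphenyl)-1,1'-binaphthyl-2,2'-diyl hydrogen phosphate, is taken to deliver the allyl group to the Si face of an aryl aldehyde (the face that gives the S carbinol); if the sense proves opposite, (R)-TRIP is used with no other change.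
Assumption: (5R)-5-(l‑menthyloxy)furan-2(5H)-one is taken as a commercial reagent.

Ring labels: ring A = guaiacyl of the ketone; ring B = phenol ring carrying the keto side chain; ring C = benzo ring of the dihydrobenzofuran; ring D = guaiacyl on C2 of the dihydrobenzofuran.

**Route**

Step 1
Reactants: 1 4-(allyloxy)-3-methoxybenzaldehyde
Product: 2 2-[4-(allyloxy)-3-methoxyphenyl]-1,3-dithiane
Conditions: propane-1,3-dithiol, BF3·OEt2 (cat.), CH2Cl2, 0 °C → rt
Reagents that add atoms: propane-1,3-dithiol, SCCCS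
Why: Lewis acid‑catalysed dithioacetalisation of an aromatic aldehyde leaves the allyl ether intact at this temperature and gives the Corey–Seebach acyl‑anion equivalent for ring C.

Step 2
Reactants: 1 4-(allyloxy)-3-methoxybenzaldehyde
Product: 3 3-allyl-4-hydroxy-5-methoxybenzaldehyde
Conditions: neat, 200 °C (sealed tube, Ar)
Reagents that add atoms: none
Why: Aromatic Claisen rearrangement ([3,3]) moves the allyl group to the only free ortho position and tautomerisation gives the phenol.

Step 3
Reactants: 3 3-allyl-4-hydroxy-5-methoxybenzaldehyde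
Product: 4 3-allyl-5-methoxy-4-(triisopropylsilyloxy)benzaldehyde
Conditions: TIPSCl, imidazole, DMAP (cat.), DMF, 40 °C
Reagents that add atoms: triisopropylsilyl chloride, CC(C)[Si](Cl)(C(C)C)C(C)C
Why: Silylation of the hindered phenol gives an ether that should survive organolithium, hydride, mild acid, 190 °C and palladium steps and is removed by fluoride at the end.

Step 4
Reactants: 2 2-[4-(allyloxy)-3-methoxyphenyl]-1,3-dithiane; 5 (5R)-5-[(1R,2S,5R)-menthyloxy]furan-2(5H)-one; 4 3-allyl-5-methoxy-4-(triisopropylsilyloxy)benzaldehyde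
Product: 8 (3S,4R,5R)-lactone carrying the ring C dithiane at C4 and the ring B hydroxybenzyl group at C3 (carbinol epimers), via 2-lithio-2-aryl-1,3-dithiane 6 (not isolated), via lithium lactone enolate 7 (not isolated)
Conditions: n-BuLi, THF, −78 °C; then 5, −78 °C; then 4, −78 → −40 °C; aq. NH4Cl
Reagents that add atoms: none
Why: Corey–Seebach dithiane anion adds in a Michael fashion anti to the menthyloxy group at C5 and the lactone enolate is trapped by aldehyde 4 in an aldol reaction trans to the new C4 substituent, so both future bridgehead carbons are set by the acetal stereocentre (auxiliary control), while the carbinol forms as an epimer mixture that step 7 makes irrelevant.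

Step 5
Reactants: 8 (3S,4R,5R)-dithianyl hydroxybenzyl lactone
Product: 9 (3S,4R,5R)-4-[4-(allyloxy)-3-methoxybenzoyl]-3-{[3-allyl-5-methoxy-4-(triisopropylsilyloxy)phenyl](hydroxy)methyl}-5-(menthyloxy)dihydrofuran-2(3H)-one
Conditions: MeI, CaCO3, MeCN/H2O (4:1), 45 °C
Reagents that add atoms: water, O
Why: Alkylative dithiane hydrolysis (S‑methylation, then hydrolysis buffered by CaCO3) is neutral and spares the alkenes, the silyl ether and the acetal, and the all‑trans lactone is already the stable epimer at the new ketone α‑carbon.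

Step 6
Reactants: 9 (3S,4R,5R)-keto lactone
Product: 10 (2R,3R)-1-[4-(allyloxy)-3-methoxyphenyl]-4-[3-allyl-5-methoxy-4-(triisopropylsilyloxy)phenyl]-2,3-bis(hydroxymethyl)butane-1,4-diol (epimers at C1 and C4)
Conditions: LiAlH4, THF, 0 °C → rt; Fieser work-up
Reagents that add atoms: none
Why: Hydride reduces the ketone and the lactone and, after collapse of the released hemiacetal to an aldehyde with loss of menthoxide, the former acetal carbon as well, giving the tetraol without touching the two non‑epimerisable central stereocentres.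

Step 7
Reactants: 10 (2R,3R)-tetraol
Product: 11 (1R,2S,5R,6S)-2-[3-allyl-5-methoxy-4-(triisopropylsilyloxy)phenyl]-6-[4-(allyloxy)-3-methoxyphenyl]-3,7-dioxabicyclo[3.3.0]octane
Conditions: (±)-10-camphorsulfonic acid (cat.), 4 Å MS, CH2Cl2, 0 °C → rt
Reagents that add atoms: none
Why: Acid‑promoted double cyclodehydration ionises each benzylic alcohol to a para‑oxygen‑stabilised cation that is captured 5‑exo by the CH2OH on the other central carbon from the convex face, so both aryl groups should end up exo whatever the carbinol configuration was, any epi isomer being separable.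

Step 8
Reactants: 11 ring C allyl ether furofuran
Product: 12 (1R,2S,5R,6S)-2-[3-allyl-5-methoxy-4-(triisopropylsilyloxy)phenyl]-6-(3-allyl-4-hydroxy-5-methoxyphenyl)-3,7-dioxabicyclo[3.3.0]octane
Conditions: N,N-diethylaniline, 190 °C (sealed tube, Ar)
Reagents that add atoms: none
Why: Aromatic Claisen rearrangement on ring C places the allyl carbon on the future C3a and at the same time unveils the phenol on the future C7a, which differentiates ring C from silyl‑protected ring B without any protecting‑group step.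

Step 9
Reactants: 12 ring C phenol
Product: 13 (1R,2S,5R,6S)-2-[3-allyl-5-methoxy-4-(triisopropylsilyloxy)phenyl]-6-[3-allyl-5-methoxy-4-(nonafluorobutanesulfonyloxy)phenyl]-3,7-dioxabicyclo[3.3.0]octane
Conditions: NfF, Et3N, DMAP (cat.), CH2Cl2, 0 °C → rt
Reagents that add atoms: nonafluorobutanesulfonyl fluoride, FS(=O)(=O)C(F)(F)C(F)(F)C(F)(F)C(F)(F)F
Why: Sulfonylation of the only free hydroxyl turns the C7a oxygen into a robust pseudohalide and blocks Wacker‑type cyclisation of the ortho‑allylphenol in the next step.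

Step 10
Reactants: 13 bis(allyl)arene nonaflate
Product: 14 bis[(E)-3-acetoxyprop-1-enyl] analogue of 13 (one cinnamyl acetate on ring B and one on ring C)
Conditions: Pd(OAc)2 (20 mol %), p-benzoquinone, 4 Å MS, DMSO/AcOH (1:1), 40 °C
Reagents that add atoms: acetic acid, CC(=O)O
Why: White‑type allylic C–H acetoxylation, in which sulfoxide‑ligated divalent palladium cleaves the benzylic‑allylic C–H bond to a π‑allyl complex that is acetoxylated at the terminus, should give the linear (E)-cinnamyl acetates because conjugation with the arene is kept.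

Step 11
Reactants: 14 bis(cinnamyl acetate)
Product: 15 bis[(E)-3-(4,4,5,5-tetramethyl-1,3,2-dioxaborolan-2-yl)prop-1-enyl] analogue of 13
Conditions: B2pin2, Pd2(dba)3 (5 mol %), DMSO, 50 °C
Reagents that add atoms: bis(pinacolato)diboron, CC1(C)OB(OC1(C)C)B1OC(C)(C)C(C)(C)O1
Why: Miyaura borylation of allylic acetates (ionisation by zerovalent palladium, transmetalation of the acetato complex with the diboron, reductive elimination at the unhindered terminus) gives the linear (E)-boronates, and the phosphine‑free catalyst should leave the hindered aryl nonaflate alone.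

Step 12
Reactants: 16 vanillin
Product: 17 3-methoxy-4-(triisopropylsilyloxy)benzaldehyde
Conditions: TIPSCl, imidazole, DMF, rt
Reagents that add atoms: triisopropylsilyl chloride, CC(C)[Si](Cl)(C(C)C)C(C)C
Why: Standard phenol silylation masks the phenols of rings A and D against periodate and MnO2 and lowers the donor strength of the aldehyde for the allylboration.

Step 13
Reactants: 15 bis[(E)-cinnamyl boronate] nonaflate; 17 3-methoxy-4-(triisopropylsilyloxy)benzaldehyde
Product: 19 furofuran carrying on ring C the closed (2S,3R)-7-methoxy-2-[3-methoxy-4-(triisopropylsilyloxy)phenyl]-3-vinyl-2,3-dihydrobenzofuran and on silylated ring B the open (1S,2R)-1-hydroxy-1-[3-methoxy-4-(triisopropylsilyloxy)phenyl]but-3-en-2-yl chain, via bis(pinacol borate) 18 (not isolated)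
Conditions: 17 (2.4 equiv), (S)-TRIP (10 mol %), 4 Å MS, toluene, −30 → 0 °C; then Pd2(dba)3 (5 mol %), t-BuBrettPhos (12 mol %), K3PO4, 80 °C; aq. NaHCO3 work-up
Reagents that add atoms: none
Why: Proposed new method: chiral phosphoric acid‑catalysed allylboration (the closest known reaction type) of both (E)-cinnamyl boronates with 17 through chair Zimmerman–Traxler transition states gives bis(borate) 18, and the new element is that these B–O alkoxides are used directly in a Buchwald‑type C–O coupling, phosphate adding to boron so that the ate complex hands the alkoxide to the arylpalladium formed by oxidative addition into the C7a–ONf bond, much as Pd–O–B intermediates do in Suzuki couplings. The dihydrofuran ring closes in a 5‑exo sense by C–O reductive elimination from a six‑membered aryl(alkoxo)palladium chelate, which forms O1–C7a after C3–C2 has been made. C2 of the benzofuran and the carbinol of the open unit are set by the catalyst (Si‑face addition), C3 and the α‑carbon of the open unit by the (E)-olefin geometry (anti adducts), and the anti adduct must close to the cis ring because the coupling touches no stereocentre. The step needs catalyst control over the remote furofuran stereocentres, closure on one side only, and reductive elimination faster than β‑hydride elimination or retro‑allylation; these are secured by the substrate‑independent facial bias of the acid, by ring C alone carrying a leaving group at C7a (ring B carries OTIPS), and by the bulky biaryl phosphine.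

Step 14
Reactants: 19 bis(vinyl) alcohol
Product: 21 triol with CH2OH on C3 of the (2S,3S)-dihydrobenzofuran and a (1S,2S)-1,3-dihydroxy-1-arylpropan-2-yl chain on ring B, via dialdehyde 20 (not isolated)
Conditions: OsO4 (cat.), NaIO4, 2,6-lutidine, dioxane/H2O (3:1), 0 °C → rt; then NaBH4, MeOH, 0 °C
Reagents that add atoms: sodium periodate (terminal oxidant, oxygen delivered through OsO4), [Na+].[O-][I](=O)(=O)=O
Why: Lemieux–Johnson cleavage of both vinyl groups followed at once by borohydride reduction in the same pot converts them to CH2OH while the enolisable α‑aryl aldehydes exist only briefly, so the cis ring and the α‑centre of the open unit should be kept.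

Step 15
Reactants: 21 triol
Product: 22 tris(triisopropylsilyl) ether of the target
Conditions: activated MnO2 (excess), CH2Cl2, rt
Reagents that add atoms: none
Why: MnO2 oxidises benzylic alcohols and leaves saturated primary alcohols untouched, so only the ring A carbinol becomes the aryl ketone under neutral conditions that should not epimerise the adjacent α‑carbon.

Step 16
Reactants: 22 tris(triisopropylsilyl) ether
Product: 23 CNP0174045.1
Conditions: TBAF, AcOH (1:1), THF, 0 °C
Reagents that add atoms: none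
Why: Fluoride cleaves the three aryl silyl ethers, and acetic acid buffers the phenoxides so that the α‑aryl β‑hydroxy ketone should escape epimerisation, retro‑aldol loss of formaldehyde and cyclodehydration to a benzofuran.

**Compound list**

1 | 4-(allyloxy)-3-methoxybenzaldehyde | C=CCOc1ccc(C=O)cc1OC | starting material
2 | 2-[4-(allyloxy)-3-methoxyphenyl]-1,3-dithiane | C=CCOc1ccc(C2SCCCS2)cc1OC | intermediate
3 | 3-allyl-4-hydroxy-5-methoxybenzaldehyde | C=CCc1cc(C=O)cc(OC)c1O | intermediate
4 | 3-allyl-5-methoxy-4-(triisopropylsilyloxy)benzaldehyde | C=CCc1cc(C=O)cc(OC)c1O[Si](C(C)C)(C(C)C)C(C)C | intermediate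
5 | (5R)-5-[(1R,2S,5R)-menthyloxy]furan-2(5H)-one | O=C1O[C@@H](O[C@@H]2C[C@H](C)CC[C@H]2C(C)C)C=C1 | starting material
6 | 2-lithio-2-[4-(allyloxy)-3-methoxyphenyl]-1,3-dithiane | [Li]C1(c2ccc(OCC=C)c(OC)c2)SCCCS1 | intermediate
7 | lithium enolate of the (4R,5R)-4-(2-aryl-1,3-dithian-2-yl)-5-(menthyloxy) lactone | [Li]OC1=C[C@@H](C2(c3ccc(OCC=C)c(OC)c3)SCCCS2)[C@H](O[C@@H]4C[C@H](C)CC[C@H]4C(C)C)O1 | intermediate
8 | (3S,4R,5R)-4-{2-[4-(allyloxy)-3-methoxyphenyl]-1,3-dithian-2-yl}-3-{[3-allyl-5-methoxy-4-(triisopropylsilyloxy)phenyl](hydroxy)methyl}-5-(menthyloxy)dihydrofuran-2(3H)-one, carbinol epimers | O=C1O[C@@H](O[C@@H]2C[C@H](C)CC[C@H]2C(C)C)[C@H](C3(c4ccc(OCC=C)c(OC)c4)SCCCS3)[C@H]1C(O)c5cc(CC=C)c(O[Si](C(C)C)(C(C)C)C(C)C)c(OC)c5 | intermediate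
9 | (3S,4R,5R)-4-[4-(allyloxy)-3-methoxybenzoyl]-3-{[3-allyl-5-methoxy-4-(triisopropylsilyloxy)phenyl](hydroxy)methyl}-5-(menthyloxy)dihydrofuran-2(3H)-one, carbinol epimers | O=C1O[C@@H](O[C@@H]2C[C@H](C)CC[C@H]2C(C)C)[C@H](C(=O)c4ccc(OCC=C)c(OC)c4)[C@H]1C(O)c5cc(CC=C)c(O[Si](C(C)C)(C(C)C)C(C)C)c(OC)c5 | intermediate
10 | (2R,3R)-1-[4-(allyloxy)-3-methoxyphenyl]-4-[3-allyl-5-methoxy-4-(triisopropylsilyloxy)phenyl]-2,3-bis(hydroxymethyl)butane-1,4-diol, epimers at C1 and C4 | OC[C@H](C(O)c1ccc(OCC=C)c(OC)c1)[C@H](CO)C(O)c2cc(CC=C)c(O[Si](C(C)C)(C(C)C)C(C)C)c(OC)c2 | intermediate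
11 | (1R,2S,5R,6S)-2-[3-allyl-5-methoxy-4-(triisopropylsilyloxy)phenyl]-6-[4-(allyloxy)-3-methoxyphenyl]-3,7-dioxabicyclo[3.3.0]octane | C=CCc2cc([C@H]3OC[C@H]4[C@@H]3CO[C@@H]4c5ccc(OCC=C)c(OC)c5)cc(OC)c2O[Si](C(C)C)(C(C)C)C(C)C | intermediate
12 | (1R,2S,5R,6S)-2-[3-allyl-5-methoxy-4-(triisopropylsilyloxy)phenyl]-6-(3-allyl-4-hydroxy-5-methoxyphenyl)-3,7-dioxabicyclo[3.3.0]octane | C=CCc2cc([C@H]3OC[C@H]4[C@@H]3CO[C@@H]4c5cc(OC)c(O)c(CC=C)c5)cc(OC)c2O[Si](C(C)C)(C(C)C)C(C)C | intermediate
13 | (1R,2S,5R,6S)-2-[3-allyl-5-methoxy-4-(triisopropylsilyloxy)phenyl]-6-[3-allyl-5-methoxy-4-(nonafluorobutanesulfonyloxy)phenyl]-3,7-dioxabicyclo[3.3.0]octane | C=CCc2cc([C@H]3OC[C@H]4[C@@H]3CO[C@@H]4c5cc(OC)c(OS(=O)(=O)C(F)(F)C(F)(F)C(F)(F)C(F)(F)F)c(CC=C)c5)cc(OC)c2O[Si](C(C)C)(C(C)C)C(C)C | intermediate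
14 | analogue of 13 with both allyl groups replaced by (E)-3-acetoxyprop-1-enyl | CC(=O)OC/C=C/c2cc([C@H]3OC[C@H]4[C@@H]3CO[C@@H]4c5cc(OC)c(OS(=O)(=O)C(F)(F)C(F)(F)C(F)(F)C(F)(F)F)c(/C=C/COC(C)=O)c5)cc(OC)c2O[Si](C(C)C)(C(C)C)C(C)C | intermediate
15 | analogue of 13 with both allyl groups replaced by (E)-3-(pinacolboryl)prop-1-enyl | CC1(C)OB(C/C=C/c2cc([C@H]3OC[C@H]4[C@@H]3CO[C@@H]4c5cc(OC)c(OS(=O)(=O)C(F)(F)C(F)(F)C(F)(F)C(F)(F)F)c(/C=C/CB6OC(C)(C)C(C)(C)O6)c5)cc(OC)c2O[Si](C(C)C)(C(C)C)C(C)C)OC1(C)C | intermediate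
16 | vanillin | COc1cc(C=O)ccc1O | starting material
17 | 3-methoxy-4-(triisopropylsilyloxy)benzaldehyde | COc1cc(C=O)ccc1O[Si](C(C)C)(C(C)C)C(C)C | intermediate
18 | bis(pinacol borate) of the double anti allylboration product, (1S,2R) on both sides, ring C still a nonaflate | COc1cc([C@@H](OB5OC(C)(C)C(C)(C)O5)[C@H](C=C)c2cc([C@H]3OC[C@H]4[C@@H]3CO[C@@H]4c3cc(OC)c(OS(=O)(=O)C(F)(F)C(F)(F)C(F)(F)C(F)(F)F)c(c3)[C@@H](C=C)[C@@H](c3ccc(O[Si](C(C)C)(C(C)C)C(C)C)c(OC)c3)OB6OC(C)(C)C(C)(C)O6)cc(OC)c2O[Si](C(C)C)(C(C)C)C(C)C)ccc1O[Si](C(C)C)(C(C)C)C(C)C | intermediate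
19 | furofuran with cis-(2S,3R)-2-aryl-3-vinyl-dihydrobenzofuran on ring C and (1S,2R)-1-hydroxy-1-arylbut-3-en-2-yl chain on ring B, three OTIPS groups | COc1cc([C@@H](O)[C@H](C=C)c2cc([C@H]3OC[C@H]4[C@@H]3CO[C@@H]4c3cc(OC)c4c(c3)[C@@H](C=C)[C@@H](c3ccc(O[Si](C(C)C)(C(C)C)C(C)C)c(OC)c3)O4)cc(OC)c2O[Si](C(C)C)(C(C)C)C(C)C)ccc1O[Si](C(C)C)(C(C)C)C(C)C | intermediate
20 | dialdehyde from cleavage of both vinyl groups of 19 | COc1cc([C@@H](O)[C@H](C=O)c2cc([C@H]3OC[C@H]4[C@@H]3CO[C@@H]4c3cc(OC)c4c(c3)[C@@H](C=O)[C@@H](c3ccc(O[Si](C(C)C)(C(C)C)C(C)C)c(OC)c3)O4)cc(OC)c2O[Si](C(C)C)(C(C)C)C(C)C)ccc1O[Si](C(C)C)(C(C)C)C(C)C | intermediate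
21 | triol: (2S,3S)-3-(hydroxymethyl)dihydrobenzofuran on ring C and (1S,2S)-1,3-dihydroxy-1-arylpropan-2-yl chain on ring B, three OTIPS groups | COc1cc([C@@H](O)[C@H](CO)c2cc([C@H]3OC[C@H]4[C@@H]3CO[C@@H]4c3cc(OC)c4c(c3)[C@@H](CO)[C@@H](c3ccc(O[Si](C(C)C)(C(C)C)C(C)C)c(OC)c3)O4)cc(OC)c2O[Si](C(C)C)(C(C)C)C(C)C)ccc1O[Si](C(C)C)(C(C)C)C(C)C | intermediate
22 | tris(triisopropylsilyl) ether of the target (phenols of rings A, B and D silylated) | COc1cc(C(=O)[C@H](CO)c2cc([C@H]3OC[C@H]4[C@@H]3CO[C@@H]4c3cc(OC)c4c(c3)[C@@H](CO)[C@@H](c3ccc(O[Si](C(C)C)(C(C)C)C(C)C)c(OC)c3)O4)cc(OC)c2O[Si](C(C)C)(C(C)C)C(C)C)ccc1O[Si](C(C)C)(C(C)C)C(C)C | intermediate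
23 | CNP0174045.1 | COc1cc(C(=O)[C@H](CO)c2cc([C@H]3OC[C@H]4[C@@H]3CO[C@@H]4c3cc(OC)c4c(c3)[C@@H](CO)[C@@H](c3ccc(O)c(OC)c3)O4)cc(OC)c2O)ccc1O | target

**Step count**

Total steps: 16. Longest linear sequence: 14 steps (steps 2, 3, 4–11 and 13–16, from compound 1 through aldehyde 4).

**Steps most likely to fail**

Step 13. The transfer of the alkoxide from boron to palladium may stall at the borate, or the arylpalladium alkoxide may undergo β‑hydride elimination or palladium hydride may shift the vinyl group into conjugation. The fallback uses known chemistry and sets out from 15 and 17. The same (S)-TRIP‑catalysed double allylboration is run alone and the borates are hydrolysed on aqueous NaHCO3 work-up to isolate the free bis‑homoallylic diol nonaflate F1. F1 is then closed in a separate Buchwald intramolecular etherification of the free alcohol (Pd2(dba)3, t-BuBrettPhos, K3PO4, toluene, 80 °C), which comes back to the route at 19.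

Step 14. The two α‑aryl aldehydes may epimerise in the basic periodate medium (cis to trans at C3, loss of the α‑centre of the open unit), and the β‑hydroxy aldehyde may cleave by retro‑aldol reaction. The fallback sets out from 19 and avoids a free aldehyde in base. Ozone in CH2Cl2 at −78 °C (titrated against Sudan Red 7B to spare the arenes) gives the bis(1,2,4-trioxolane) F2, which NaBH4 in EtOH reduces directly at −78 → 0 °C, returning to the route at 21.

Step 10. The twofold C–H oxidation may stop halfway, give branched acetate or Wacker ketone, or the warm acetic acid may erode the furofuran configuration. The fallback sets out from 13 and avoids C–H oxidation. Both allyl groups are isomerised with RuHCl(CO)(PPh3)3 (toluene, 80 °C) to the bis[(E)-prop-1-enyl]arene F3. Cross‑metathesis with vinylboronic acid pinacol ester (second‑generation Hoveyda–Grubbs catalyst, CH2Cl2, 40 °C) gives the bis[(E)-2-borylvinyl]arene F4. Matteson homologation (ICH2Cl, n-BuLi, THF, −78 °C → rt) then inserts the CH2 group by 1,2‑migration of the alkenyl group and comes back to the route at 15, bypassing 14.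

Further compounds
F1 | step 13 | bis-homoallylic diol nonaflate, (1S,2R) on both sides, free secondary alcohols | COc1cc([C@@H](O)[C@H](C=C)c2cc([C@H]3OC[C@H]4[C@@H]3CO[C@@H]4c3cc(OC)c(OS(=O)(=O)C(F)(F)C(F)(F)C(F)(F)C(F)(F)F)c(c3)[C@@H](C=C)[C@@H](c3ccc(O[Si](C(C)C)(C(C)C)C(C)C)c(OC)c3)O)cc(OC)c2O[Si](C(C)C)(C(C)C)C(C)C)ccc1O[Si](C(C)C)(C(C)C)C(C)C
F2 | step 14 | bis(1,2,4-trioxolane) from ozonolysis of both vinyl groups of 19 | COc1cc([C@@H](O)[C@H](C5OCOO5)c2cc([C@H]3OC[C@H]4[C@@H]3CO[C@@H]4c3cc(OC)c4c(c3)[C@@H](C5OCOO5)[C@@H](c3ccc(O[Si](C(C)C)(C(C)C)C(C)C)c(OC)c3)O4)cc(OC)c2O[Si](C(C)C)(C(C)C)C(C)C)ccc1O[Si](C(C)C)(C(C)C)C(C)C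
F3 | step 10 | analogue of 13 with both allyl groups isomerised to (E)-prop-1-enyl | C/C=C/c2cc([C@H]3OC[C@H]4[C@@H]3CO[C@@H]4c5cc(OC)c(OS(=O)(=O)C(F)(F)C(F)(F)C(F)(F)C(F)(F)F)c(/C=C/C)c5)cc(OC)c2O[Si](C(C)C)(C(C)C)C(C)C
F4 | step 10 | analogue of 13 with both allyl groups replaced by (E)-2-(pinacolboryl)vinyl | CC1(C)OB(/C=C/c2cc([C@H]3OC[C@H]4[C@@H]3CO[C@@H]4c5cc(OC)c(OS(=O)(=O)C(F)(F)C(F)(F)C(F)(F)C(F)(F)F)c(/C=C/B6OC(C)(C)C(C)(C)O6)c5)cc(OC)c2O[Si](C(C)C)(C(C)C)C(C)C)OC1(C)C
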